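**Strategy**

The route rests on disconnecting the bond between C2 of the oxolane ring (the O–CH carbon) and C1′ of the C15 side chain. The key step exploits the β-hydroxy acid hidden in the target: ring oxygen O1, C2, C3 and the exocyclic carboxyl carbon on C3. This unit is held in a six-membered 1,3-dioxin-4-one, a spiro acylal of menthone that is absent from the target. Copper-catalysed conjugate addition of the side-chain Grignard reagent forms C2–C1′, and the enolate is alkylated in the same flask with methyl bromoacetate, setting both stereocentres trans on the acylal ring. Acid then switches the six-membered ring to the cis-γ-lactone; methylenation and a terminal Wacker oxidation finish the synthesis.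

Key step: step 4

Numbering: the target is numbered as an oxolane (O1, C2 with the side chain, C3 with CO2H, C4 methylidene, C5 lactone carbonyl). In the spiro acylals 9, 11 and 12 (1,5-dioxaspiro[5.5]undecane numbering) C4 and C3 are the future oxolane C2 and C3, and O5 is the future ring oxygen.

Assumption: a nucleophile attacks the dioxinone of either spiro epimer on the face remote from the isopropyl-bearing carbon C7, so a single epimer, that with O5 axial on the menthane chair (9), is used; the menthone enantiomer that leads to the (S) carbinol is chosen by trial.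

**Route**

Step 1
Reactants: 1 11-bromoundec-1-ene; 2 1,4-dibromobutane
Product: 4 15-bromopentadec-1-ene, via undec-10-en-1-ylmagnesium bromide 3 (not isolated)
Conditions: Mg, THF, 40 °C; then 2 (4 equiv), Li2CuCl4 (3 mol%), THF, −10 → 20 °C
Reagents that add atoms: none
Why: The copper-catalysed cross-coupling of Grignard reagent 3 with a primary alkyl bromide (Kochi coupling) should stop at mono-substitution because 2 is used in excess, and no stereocentre is formed.

Step 2
Reactants: 5 5-(methoxymethylidene)-2,2-dimethyl-1,3-dioxane-4,6-dione
Product: 6 5-(hydroxymethylidene)-2,2-dimethyl-1,3-dioxane-4,6-dione (formyl Meldrum's acid)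
Conditions: 2 M aq. HCl, 20 °C
Reagents that add atoms: water, O
Why: Acid-catalysed hydrolysis of the enol ether of this vinylogous acid (addition–elimination at the methylidene carbon) should give the hydrogen-bonded enol 6, which forms no stereocentre.

Step 3
Reactants: 6 formyl Meldrum's acid; 7 enantiopure menthone (whichever series gives 4S in step 4)
Product: 9 10-methyl-7-(propan-2-yl)-1,5-dioxaspiro[5.5]undec-3-en-2-one, via formylketene 8 (not isolated)
Conditions: 7 (3 equiv), toluene, 110 °C; chromatography
Reagents that add atoms: none
Why: Thermal retro-[4+2] fragmentation of 6 releases formylketene 8, which the C=O group of 7 should trap in a hetero-[4+2] cycloaddition (the acylketene–ketone route to 1,3-dioxin-4-ones); the spiro centre C6 forms without useful selectivity, so 9 (O5 axial) is separated from its spiro epimer by chromatography and the epimer is recycled, since the cycloaddition reverses on heating.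

Step 4
Reactants: 4 15-bromopentadec-1-ene; 9 spiro dioxinone
Product: 12 methyl 2-[(3S,4S)-10-methyl-2-oxo-4-(pentadec-14-en-1-yl)-7-(propan-2-yl)-1,5-dioxaspiro[5.5]undecan-3-yl]acetate, via pentadec-14-en-1-ylmagnesium bromide 10 (not isolated), via bromomagnesium enolate 11 (not isolated)
Conditions: 4, Mg, THF, 40 °C; then slow addition to 9, CuBr·SMe2 (10 mol%), THF, −78 °C; then BrCH2CO2Me, DMPU, −78 → −30 °C
Reagents that add atoms: methyl bromoacetate, COC(=O)CBr
Why: The copper(I)-catalysed conjugate addition of 10 to the C3=C4 bond of 9 (π-complexation, oxidative addition at C4, reductive elimination) should form the C4–C1′ bond and leave the magnesium enolate 11, which is C-alkylated at C3 by methyl bromoacetate once DMPU is added; the closest known reaction types are cuprate additions to chiral 1,3-dioxin-4-ones and the tandem conjugate addition–enolate alkylation of unsaturated lactones, with the alkylation mirroring trans-selective dioxanone (Fráter–Seebach-type) alkylations. No ring is closed. The C4 stereocentre (S) is controlled by the spiro centre C6, whose equatorial isopropyl-bearing arm C7 shields one face of the nearly flat dioxinone so that the chain should enter from the C11 side. The C3 stereocentre (S) is controlled by the new C4 substituent, the electrophile entering the enolate anti to the adjacent alkyl chain to give the trans-3,4 acylal, which is also the diequatorial, thermodynamically preferred arrangement of the six-membered ring. The step needs 1,4- rather than 1,2-addition, secured by the copper catalyst and slow addition of 10 at −78 °C, and it needs 11 to be alkylated before it ring-opens by β-elimination of the C4–O5 bond, secured by the poor orbital overlap of that endocyclic bond with the enolate and by staying below −30 °C. Because the later ring switch makes the exocyclic C3 arm endocyclic and the endocyclic C2 carbonyl exocyclic, trans on the acylal ring corresponds to cis on the γ-lactone, the relationship the target requires.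

Step 5
Reactants: 12 alkylated spiro acylal
Product: 14 (2S,3S)-5-oxo-2-(pentadec-14-en-1-yl)oxolane-3-carboxylic acid, via hydroxy acid ester 13 (not isolated)
Conditions: 2 M aq. HCl, THF, 45 °C
Reagents that add atoms: water, O
Why: Aqueous acid should hydrolyse the acylal at the spiro carbon and the acyl C2–O1 bond while the alkyl C4–O5 bond stays intact, so the carbinol keeps its configuration, and hydroxy ester 13 then lactonises by acid-catalysed transesterification to the γ-lactone, in which the trans-3,4 pair of 12 has become the cis-2,3 pair without any base that could epimerise C3.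

Step 6
Reactants: 14 cis-lactone acid
Product: 16 (2S,3S)-4-methylidene-5-oxo-2-(pentadec-14-en-1-yl)oxolane-3-carboxylic acid, via malonic acid 15 (not isolated)
Conditions: MeOMgOCO2Me (2 M in DMF), 135 °C; 6 M HCl, 0 °C; then 37% aq. HCHO, PhNHMe, NaOAc, AcOH, 20 °C
Reagents that add atoms: formaldehyde, C=O
Why: Stiles carboxylation of the lactone α-carbon with methoxymagnesium methyl carbonate followed by decarboxylative Mannich methylenation of malonic acid 15 is the standard entry to α-methylidene paraconic acids, C3 being shielded from epimerisation as its carboxylate and the remote terminal alkene being inert.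

Step 7
Reactants: 16 methylidene lactone acid
Product: 17 allo-pertusaric acid, (2S,3S)-4-methylidene-5-oxo-2-(14-oxopentadecyl)oxolane-3-carboxylic acid
Conditions: PdCl2 (10 mol%), Cu(OAc)2 (20 mol%), O2 (1 atm), DMA/H2O 7:1, 20 °C
Reagents that add atoms: water, O
Why: Tsuji–Wacker oxidation should convert the monosubstituted terminal alkene into the methyl ketone with Markovnikov selectivity by hydroxypalladation and β-hydride elimination, whereas the electron-poor 1,1-disubstituted methylidene lactone is expected to be inert, and no stereocentre is touched.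

**Compound list**

1 | 11-bromoundec-1-ene | C=CCCCCCCCCCBr | starting material
2 | 1,4-dibromobutane | BrCCCCBr | starting material
3 | undec-10-en-1-ylmagnesium bromide | C=CCCCCCCCCC[Mg]Br | intermediate
4 | 15-bromopentadec-1-ene | C=CCCCCCCCCCCCCCBr | intermediate
5 | 5-(methoxymethylidene)-2,2-dimethyl-1,3-dioxane-4,6-dione | COC=C1C(=O)OC(C)(C)OC1=O | starting material
6 | 5-(hydroxymethylidene)-2,2-dimethyl-1,3-dioxane-4,6-dione | OC=C1C(=O)OC(C)(C)OC1=O | intermediate
7 | menthone, trans-5-methyl-2-(propan-2-yl)cyclohexan-1-one (one enantiomer, drawn without stereodescriptors here and in its O5-axial spiro acylals) | CC(C)C1CCC(C)CC1=O | starting material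
8 | formylketene (3-oxoprop-1-en-1-one) | O=CC=C=O | intermediate
9 | 10-methyl-7-(propan-2-yl)-1,5-dioxaspiro[5.5]undec-3-en-2-one | CC(C)C1CCC(C)CC12OC=CC(=O)O2 | intermediate
10 | pentadec-14-en-1-ylmagnesium bromide | C=CCCCCCCCCCCCCC[Mg]Br | intermediate
11 | {[(4S)-10-methyl-4-(pentadec-14-en-1-yl)-7-(propan-2-yl)-1,5-dioxaspiro[5.5]undec-2-en-2-yl]oxy}magnesium bromide | CC(C)C1CCC(C)CC12O[C@@H](CCCCCCCCCCCCCC=C)C=C(O[Mg]Br)O2 | intermediate
12 | methyl 2-[(3S,4S)-10-methyl-2-oxo-4-(pentadec-14-en-1-yl)-7-(propan-2-yl)-1,5-dioxaspiro[5.5]undecan-3-yl]acetate | CC(C)C1CCC(C)CC12O[C@@H](CCCCCCCCCCCCCC=C)[C@H](CC(=O)OC)C(=O)O2 | intermediate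
13 | (2S)-2-[(1S)-1-hydroxyhexadec-15-en-1-yl]-4-methoxy-4-oxobutanoic acid | O[C@@H](CCCCCCCCCCCCCC=C)[C@H](CC(=O)OC)C(=O)O | intermediate
14 | (2S,3S)-5-oxo-2-(pentadec-14-en-1-yl)oxolane-3-carboxylic acid | C1C(=O)O[C@@H](CCCCCCCCCCCCCC=C)[C@H]1C(=O)O | intermediate
15 | (2S,3S)-5-oxo-2-(pentadec-14-en-1-yl)oxolane-3,4-dicarboxylic acid (C4 not defined) | OC(=O)C1C(=O)O[C@@H](CCCCCCCCCCCCCC=C)[C@H]1C(=O)O | intermediate
16 | (2S,3S)-4-methylidene-5-oxo-2-(pentadec-14-en-1-yl)oxolane-3-carboxylic acid | C=C1C(=O)O[C@@H](CCCCCCCCCCCCCC=C)[C@H]1C(=O)O | intermediate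
17 | allo-pertusaric acid, (2S,3S)-4-methylidene-5-oxo-2-(14-oxopentadecyl)oxolane-3-carboxylic acid | C=C1C(=O)O[C@@H](CCCCCCCCCCCCCC(C)=O)[C@H]1C(=O)O | target

**Step count**

Total step count: 7. Longest linear sequence: 6 steps (steps 2–7, from 5); step 1 is the only branch step.

**Steps most likely to fail**

Step 4 (key step). Enolate 11 may ring-open by β-elimination or react sluggishly as a magnesium enolate. The facial selectivity of the alkylation may also be eroded, because the adjacent chain and the remote isopropyl arm direct the electrophile to opposite faces. Fallback, setting out from 4 and 9: the conjugate addition is run as in step 4 but quenched at −78 °C with aqueous NH4Cl, giving the saturated acylal (4S)-10-methyl-4-(pentadec-14-en-1-yl)-7-(propan-2-yl)-1,5-dioxaspiro[5.5]undecan-2-one F1. Methanolysis (K2CO3, MeOH, 0 °C) removes the auxiliary and gives methyl (3S)-3-hydroxyoctadec-17-enoate F2. Fráter–Seebach alkylation of its dianion (LDA 2.2 equiv, THF, −50 → −20 °C; methyl bromoacetate) should give, under chelate control that does not depend on the auxiliary, the anti diester dimethyl (2S)-2-[(1S)-1-hydroxyhexadec-15-en-1-yl]butanedioate F3. Saponification and acidification (LiOH, THF/H2O; then 2 M HCl) lactonise F3 and bring the route back at 14.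

Step 3. Trapping of formylketene by the hindered ketone may be inefficient because the ketene condenses with itself, and the spiro centre may form mainly in the unwanted sense. Fallback, setting out from 7: commercial 3-hydroxypropanoic acid is silylated (TMSCl, Et3N) to trimethylsilyl 3-[(trimethylsilyl)oxy]propanoate F4. This is condensed with 7 under silyl triflate catalysis (TMSOTf 5 mol%, CH2Cl2, −78 °C) to the saturated spiro acylal 10-methyl-7-(propan-2-yl)-1,5-dioxaspiro[5.5]undecan-2-one F5, the spiro epimers being separated and the unwanted one re-equilibrated with acid. Enolate selenation (LDA, PhSeBr, THF, −78 °C) gives 10-methyl-3-(phenylselanyl)-7-(propan-2-yl)-1,5-dioxaspiro[5.5]undecan-2-one F6. Oxidation with H2O2/pyridine at 0 °C then triggers selenoxide syn-elimination towards C4–H and brings the route back at 9.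

Step 7. Palladium hydride species may move the exocyclic methylidene into the ring or the terminal alkene along the chain, and the free acid may slow the oxidation. Fallback, setting out from 14: the Wacker oxidation is run under the step 7 conditions before the methylidene exists, giving (2S,3S)-5-oxo-2-(14-oxopentadecyl)oxolane-3-carboxylic acid F7. The ketone is masked with 1,2-bis(trimethylsilyloxy)ethane and catalytic TMSOTf (CH2Cl2, −78 °C) as (2S,3S)-2-[13-(2-methyl-1,3-dioxolan-2-yl)tridecyl]-5-oxooxolane-3-carboxylic acid F8. Carboxylation–methylenation as in step 6 gives (2S,3S)-4-methylidene-2-[13-(2-methyl-1,3-dioxolan-2-yl)tridecyl]-5-oxooxolane-3-carboxylic acid F9. PPTS in aqueous acetone (40 °C) removes the dioxolane and brings the route back at 17.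

Further compounds
F1 | step 4 | (4S)-10-methyl-4-(pentadec-14-en-1-yl)-7-(propan-2-yl)-1,5-dioxaspiro[5.5]undecan-2-one | CC(C)C1CCC(C)CC12O[C@@H](CCCCCCCCCCCCCC=C)CC(=O)O2
F2 | step 4 | methyl (3S)-3-hydroxyoctadec-17-enoate | COC(=O)C[C@@H](O)CCCCCCCCCCCCCC=C
F3 | step 4 | dimethyl (2S)-2-[(1S)-1-hydroxyhexadec-15-en-1-yl]butanedioate | O[C@@H](CCCCCCCCCCCCCC=C)[C@H](CC(=O)OC)C(=O)OC
F4 | step 3 | trimethylsilyl 3-[(trimethylsilyl)oxy]propanoate | C[Si](C)(C)OCCC(=O)O[Si](C)(C)C
F5 | step 3 | 10-methyl-7-(propan-2-yl)-1,5-dioxaspiro[5.5]undecan-2-one | CC(C)C1CCC(C)CC12OCCC(=O)O2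
F6 | step 3 | 10-methyl-3-(phenylselanyl)-7-(propan-2-yl)-1,5-dioxaspiro[5.5]undecan-2-one | CC(C)C1CCC(C)CC12OCC([Se]c3ccccc3)C(=O)O2
F7 | step 7 | (2S,3S)-5-oxo-2-(14-oxopentadecyl)oxolane-3-carboxylic acid | C1C(=O)O[C@@H](CCCCCCCCCCCCCC(C)=O)[C@H]1C(=O)O
F8 | step 7 | (2S,3S)-2-[13-(2-methyl-1,3-dioxolan-2-yl)tridecyl]-5-oxooxolane-3-carboxylic acid | C1C(=O)O[C@@H](CCCCCCCCCCCCCC2(C)OCCO2)[C@H]1C(=O)O
F9 | step 7 | (2S,3S)-4-methylidene-2-[13-(2-methyl-1,3-dioxolan-2-yl)tridecyl]-5-oxooxolane-3-carboxylic acid | C=C1C(=O)O[C@@H](CCCCCCCCCCCCCC2(C)OCCO2)[C@H]1C(=O)O
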